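**Retrosynthetic overview**

1. Ring atoms are labelled C1–C14 as in the target SMILES (C1 stereocentre; C3=C4 with CH2OH on C4; C7=C8 E; C11=C12 Z). The only ring, the 14-membered carbocycle, is closed last: desilylation and Pd/hydride desulfonylation lead back to a macrocyclic allylic sulfone, closed at C9–C10 by intramolecular alkylation of a C10 sulfone carbanion with a C9 allylic bromide.
2. The open chain is cut at C2–C3 (B-alkyl Suzuki–Miyaura) into a C2 alkyl pinacolboronate (C10–C14, C1, C2, side chain) and a (Z)-iodoalkene (C3–C9).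
3. C1 and the C1–C2 bond come from the new step: copper-catalysed enantioselective SN2' substitution of a 2-alkyl (Z)-allylic phosphate with bis(pinacolato)borylmethane, which also creates the exocyclic methylene of the side chain.
4. The phosphate comes from hydroboration/Suzuki union (C14–C1) of a (Z)-diene, made from commercial (Z)-3-methylpent-2-en-4-yn-1-ol, with an iodo allylic alcohol.
5. That iodo allylic alcohol (copper-catalysed anti-carbomagnesiation of propargyl alcohol with homoprenyl Grignard, then iodine) is used twice: as C1 plus side chain, and, after allylic oxidation, as C3–C9.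

Assumption: 5-bromo-2-methylpent-2-ene, (Z)-3-methylpent-2-en-4-yn-1-ol and bis(pinacolato)borylmethane are bought; the chiral imidazolinium ligand of step 8 is a catalyst component made separately and is not counted.

**Route**

Step 1
Reactants: 1 5-bromo-2-methylpent-2-ene; 2 prop-2-yn-1-ol
Product: 5 (2Z)-3-iodo-2-(4-methylpent-3-en-1-yl)prop-2-en-1-ol, via homoprenylmagnesium bromide 3 (not isolated), via chelated alkenylmagnesium alkoxide 4 (not isolated)
Conditions: Mg, THF, 40 °C; then 2 (0.4 equiv), CuI (10 mol %), THF, −10 °C to rt, 16 h; then I2, THF, −20 °C; aq. NH4Cl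
Reagents that add atoms: iodine, II
Why: Copper-catalysed anti-carbomagnesiation of propargyl alcohol (Duboudin-type) puts the alkyl group on C2 and magnesium on C3 inside a five-membered alkoxide chelate, so iodinolysis with retention gives only the isomer with iodine cis to CH2OH.

Step 2
Reactants: 5 (2Z)-3-iodo-2-(4-methylpent-3-en-1-yl)prop-2-en-1-ol
Product: 6 tert-butyl{[(2Z)-3-iodo-2-(4-methylpent-3-en-1-yl)prop-2-en-1-yl]oxy}diphenylsilane
Conditions: TBDPSCl, imidazole, CH2Cl2, 0 °C to rt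
Reagents that add atoms: tert-butyl(chloro)diphenylsilane, CC(C)(C)[Si](Cl)(c1ccccc1)c1ccccc1
Why: Routine imidazole-promoted silylation of a primary alcohol; this silyl ether survives every later step up to the final fluoride cleavage.

Step 3
Reactants: 6 tert-butyl{[(2Z)-3-iodo-2-(4-methylpent-3-en-1-yl)prop-2-en-1-yl]oxy}diphenylsilane
Product: 7 (2E,6Z)-6-{[tert-butyl(diphenyl)silyl]oxymethyl}-7-iodo-2-methylhepta-2,6-dien-1-ol
Conditions: SeO2 (0.5 equiv), t-BuOOH (3 equiv), salicylic acid (10 mol %), CH2Cl2, rt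
Reagents that add atoms: tert-butyl hydroperoxide, CC(C)(C)OO
Why: SeO2/t-BuOOH allylic oxidation (ene reaction, then [2,3]-shift) attacks the electron-rich prenyl terminus at its (E)-methyl group while the iodoalkene is deactivated, giving the E allylic alcohol whose carbinol carbon becomes C9.

Step 4
Reactants: 8 (2Z)-3-methylpent-2-en-4-yn-1-ol
Product: 9 tert-butyl(dimethyl){[(2Z)-3-methylpent-2-en-4-yn-1-yl]oxy}silane
Conditions: TBSCl, imidazole, CH2Cl2, 0 °C to rt
Reagents that add atoms: tert-butyl(chloro)dimethylsilane, CC(C)(C)[Si](C)(C)Cl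
Why: Routine silylation; the commercial enynol already carries the Z trisubstituted alkene that becomes C11=C12.

Step 5
Reactants: 9 tert-butyl(dimethyl){[(2Z)-3-methylpent-2-en-4-yn-1-yl]oxy}silane
Product: 10 tert-butyl(dimethyl){[(2Z)-3-methylpenta-2,4-dien-1-yl]oxy}silane
Conditions: H2 (1 atm), Pd/CaCO3 poisoned with Pb(OAc)2, quinoline, hexane, rt, stopped at 1 equiv H2
Reagents that add atoms: none
Why: Lindlar-type semihydrogenation of the terminal alkyne stops at the vinyl group and does not touch or isomerise the trisubstituted Z alkene.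

Step 6
Reactants: 10 tert-butyl(dimethyl){[(2Z)-3-methylpenta-2,4-dien-1-yl]oxy}silane; 5 (2Z)-3-iodo-2-(4-methylpent-3-en-1-yl)prop-2-en-1-ol
Product: 12 (2Z,6Z)-8-{[tert-butyl(dimethyl)silyl]oxy}-6-methyl-2-(4-methylpent-3-en-1-yl)octa-2,6-dien-1-ol, via B-alkyl-9-BBN borane 11 (not isolated)
Conditions: 9-BBN (1.1 equiv), THF, 0 °C to rt; then 5 (0.9 equiv), Pd(dppf)Cl2·CH2Cl2 (5 mol %), AsPh3 (10 mol %), Cs2CO3, DMF/THF/H2O, rt
Reagents that add atoms: none
Why: 9-BBN adds boron only to the terminal CH2 of the vinyl group (the trisubstituted alkene is inert), and the B-alkyl Suzuki–Miyaura coupling with the iodoalkene proceeds with retention, so the new chain (C14) ends up cis to CH2OH at the C14–C1 junction.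

Step 7
Reactants: 12 (2Z,6Z)-8-{[tert-butyl(dimethyl)silyl]oxy}-6-methyl-2-(4-methylpent-3-en-1-yl)octa-2,6-dien-1-ol
Product: 13 (2Z,6Z)-8-{[tert-butyl(dimethyl)silyl]oxy}-6-methyl-2-(4-methylpent-3-en-1-yl)octa-2,6-dien-1-yl diethyl phosphate
Conditions: ClP(O)(OEt)2, Et3N, DMAP (10 mol %), CH2Cl2, 0 °C
Reagents that add atoms: diethyl chlorophosphate, CCOP(=O)(Cl)OCC
Why: Standard phosphorylation of a primary allylic alcohol installs the leaving group needed for copper-catalysed SN2' chemistry.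

Step 8
Reactants: 13 (2Z,6Z)-8-{[tert-butyl(dimethyl)silyl]oxy}-6-methyl-2-(4-methylpent-3-en-1-yl)octa-2,6-dien-1-yl diethyl phosphate; 14 2,2'-methylenebis(4,4,5,5-tetramethyl-1,3,2-dioxaborolane)
Product: 15 tert-butyl{[(2Z,6S)-3,11-dimethyl-7-methylidene-6-[(4,4,5,5-tetramethyl-1,3,2-dioxaborolan-2-yl)methyl]dodeca-2,10-dien-1-yl]oxy}dimethylsilane
Conditions: 14 (2.0 equiv), CuCl (5 mol %), enantiopure 1-(2,6-diethylphenyl)-4,5-diphenyl-3-(2-sulfonatophenyl)-4,5-dihydroimidazolium inner salt (5.5 mol %, the antipode that gives 6S), NaOMe (1.5 equiv), THF, 22 °C, 24 h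
Reagents that add atoms: none
Why: Proposed new method: NHC–copper-catalysed enantioselective SN2' transfer of a CH2Bpin group to a 2-alkyl (β-branched) Z-allylic phosphate, a substrate class not yet shown for this nucleophile; NaOMe turns 14 into a borate that transmetalates to the chiral sulfonate-bridged NHC–Cu–OMe complex, the resulting Cu–CH2Bpin species adds anti to the phosphate at the γ-carbon (C1) in a sodium-bridged, phosphate-bound transition state, and reductive elimination from the trivalent copper σ-allyl gives the branched product with the new 1,1-disubstituted alkene, the ligand controlling which face of C1 is attacked (the Z geometry fixed in step 6 makes this a single diastereomeric pathway) and the smaller 2,6-diethylphenyl N-aryl group being proposed to make room for the β-alkyl chain; closest known reaction types are the NHC–copper-catalysed enantioselective allylic substitution of γ-substituted allylic phosphates with bis(pinacolato)borylmethane and the copper/phosphoramidite SN2' alkylation of 2-substituted allylic chlorides with Grignard reagents.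

Step 9
Reactants: 15 tert-butyl{[(2Z,6S)-3,11-dimethyl-7-methylidene-6-[(4,4,5,5-tetramethyl-1,3,2-dioxaborolan-2-yl)methyl]dodeca-2,10-dien-1-yl]oxy}dimethylsilane
Product: 16 (2Z,6S)-3,11-dimethyl-7-methylidene-6-[(4,4,5,5-tetramethyl-1,3,2-dioxaborolan-2-yl)methyl]dodeca-2,10-dien-1-ol
Conditions: PPTS (20 mol %), MeOH, rt
Reagents that add atoms: none
Why: Acid-catalysed methanolysis removes the primary allylic TBS ether under conditions that leave the pinacol boronate, the alkenes and the stereocentre untouched.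

Step 10
Reactants: 16 (2Z,6S)-3,11-dimethyl-7-methylidene-6-[(4,4,5,5-tetramethyl-1,3,2-dioxaborolan-2-yl)methyl]dodeca-2,10-dien-1-ol
Product: 17 2-[(2S,5Z)-7-chloro-5-methyl-2-(6-methylhepta-1,5-dien-2-yl)hept-5-en-1-yl]-4,4,5,5-tetramethyl-1,3,2-dioxaborolane
Conditions: NCS, Me2S, CH2Cl2, −30 to 0 °C
Reagents that add atoms: N-chlorosuccinimide, O=C1CCC(=O)N1Cl
Why: Corey–Kim chlorination converts the allylic alcohol into the chloride by SN2 displacement of an alkoxysulfonium ion, without allylic transposition or loss of the Z geometry.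

Step 11
Reactants: 17 2-[(2S,5Z)-7-chloro-5-methyl-2-(6-methylhepta-1,5-dien-2-yl)hept-5-en-1-yl]-4,4,5,5-tetramethyl-1,3,2-dioxaborolane
Product: 18 2-[(2S,5Z)-7-(benzenesulfonyl)-5-methyl-2-(6-methylhepta-1,5-dien-2-yl)hept-5-en-1-yl]-4,4,5,5-tetramethyl-1,3,2-dioxaborolane
Conditions: PhSO2Na, DMF, rt
Reagents that add atoms: sodium benzenesulfinate, [Na+].[O-]S(=O)c1ccccc1
Why: SN2 S-alkylation of the sulfinate by the primary allylic chloride in DMF gives the C10 sulfone with the Z alkene intact.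

Step 12
Reactants: 18 2-[(2S,5Z)-7-(benzenesulfonyl)-5-methyl-2-(6-methylhepta-1,5-dien-2-yl)hept-5-en-1-yl]-4,4,5,5-tetramethyl-1,3,2-dioxaborolane; 7 (2E,6Z)-6-{[tert-butyl(diphenyl)silyl]oxymethyl}-7-iodo-2-methylhepta-2,6-dien-1-ol
Product: 19 (2E,6Z,9R,12Z)-14-(benzenesulfonyl)-6-{[tert-butyl(diphenyl)silyl]oxymethyl}-2,12-dimethyl-9-(6-methylhepta-1,5-dien-2-yl)tetradeca-2,6,12-trien-1-ol
Conditions: 18 (1.2 equiv), Pd(OAc)2 (5 mol %), RuPhos (10 mol %), KOH (3 equiv), THF/H2O 10:1, 45 °C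
Reagents that add atoms: none
Why: B-alkyl Suzuki–Miyaura coupling of the hydroxide-activated primary alkyl pinacolboronate with the iodoalkene forms C2–C3 with retention of the alkene geometry (C2 cis to CH2OSi), and the sulfone, free alcohol and silyl ether are tolerated at this temperature.

Step 13
Reactants: 19 (2E,6Z,9R,12Z)-14-(benzenesulfonyl)-6-{[tert-butyl(diphenyl)silyl]oxymethyl}-2,12-dimethyl-9-(6-methylhepta-1,5-dien-2-yl)tetradeca-2,6,12-trien-1-ol
Product: 20 tert-butyl{[(2Z,6E)-2-[(3R,6Z)-8-(benzenesulfonyl)-6-methyl-3-(6-methylhepta-1,5-dien-2-yl)oct-6-en-1-ylidene]-8-bromo-7-methyloct-6-en-1-yl]oxy}diphenylsilane (the C9 bromide of 19)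
Conditions: CBr4, PPh3, CH2Cl2, 0 °C
Reagents that add atoms: carbon tetrabromide, BrC(Br)(Br)Br
Why: Appel bromination of the primary allylic alcohol is an SN2 process without transposition and leaves the sulfone and silyl ether alone.

Step 14
Reactants: 20 the C9 bromide of 19
Product: 22 tert-butyl{[(1Z,4R,7Z,11E)-9-(benzenesulfonyl)-7,11-dimethyl-4-(6-methylhepta-1,5-dien-2-yl)cyclotetradeca-1,7,11-trien-1-yl]methoxy}diphenylsilane (both epimers at the sulfone carbon), via potassium sulfonyl carbanion 21 (not isolated)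
Conditions: KN(SiMe3)2 (1.5 equiv), THF, −78 to −20 °C, slow addition of 20, final 0.002 M
Reagents that add atoms: none
Why: Intramolecular α-alkylation of the allylic sulfone carbanion by the primary allylic bromide under high dilution (Julia-type sulfone alkylation, the classical closure of cembranoid 14-membered rings) forms C9–C10; C1 is untouched and the new sulfone-bearing centre is erased in step 15.

Step 15
Reactants: 22 macrocyclic sulfone
Product: 23 tert-butyl{[(1Z,4R,7Z,11E)-7,11-dimethyl-4-(6-methylhepta-1,5-dien-2-yl)cyclotetradeca-1,7,11-trien-1-yl]methoxy}diphenylsilane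
Conditions: Pd(dppp)Cl2 (10 mol %), LiBHEt3 (3 equiv), THF, 0 °C to rt
Reagents that add atoms: none
Why: Palladium-catalysed hydride displacement of the allylic sulfone goes through a π-allyl palladium intermediate that takes hydride at its less substituted terminus (C10), so the sulfone is removed with the C11=C12 alkene kept in place and Z.

Step 16
Reactants: 23 silyl ether of the target
Product: 24 [(1Z,4R,7Z,11E)-7,11-dimethyl-4-(6-methylhepta-1,5-dien-2-yl)cyclotetradeca-1,7,11-trien-1-yl]methanol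
Conditions: Bu4NF, THF, 0 °C to rt
Reagents that add atoms: none
Why: Fluoride cleaves the silyl ether without touching the polyene, giving the target with C1 (R) as set in step 8.

**Compound list**

1 | 5-bromo-2-methylpent-2-ene | CC(C)=CCCBr | starting material
2 | prop-2-yn-1-ol | C#CCO | starting material
3 | (4-methylpent-3-en-1-yl)magnesium bromide | CC(C)=CCC[Mg]Br | intermediate (not isolated)
4 | bromomagnesium (2Z)-3-(bromomagnesio)-2-(4-methylpent-3-en-1-yl)prop-2-en-1-olate (Mg cis to CH2O) | Br[Mg]/C=C(/CCC=C(C)C)CO[Mg]Br | intermediate (not isolated)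
5 | (2Z)-3-iodo-2-(4-methylpent-3-en-1-yl)prop-2-en-1-ol (I cis to CH2OH) | I/C=C(/CCC=C(C)C)CO | intermediate
6 | tert-butyl{[(2Z)-3-iodo-2-(4-methylpent-3-en-1-yl)prop-2-en-1-yl]oxy}diphenylsilane | I/C=C(/CCC=C(C)C)CO[Si](c1ccccc1)(c1ccccc1)C(C)(C)C | intermediate
7 | (2E,6Z)-6-{[tert-butyl(diphenyl)silyl]oxymethyl}-7-iodo-2-methylhepta-2,6-dien-1-ol | I/C=C(/CC/C=C(\C)CO)CO[Si](c1ccccc1)(c1ccccc1)C(C)(C)C | intermediate
8 | (2Z)-3-methylpent-2-en-4-yn-1-ol | OC/C=C(/C)C#C | starting material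
9 | tert-butyl(dimethyl){[(2Z)-3-methylpent-2-en-4-yn-1-yl]oxy}silane | CC(C)(C)[Si](C)(C)OC/C=C(/C)C#C | intermediate
10 | tert-butyl(dimethyl){[(2Z)-3-methylpenta-2,4-dien-1-yl]oxy}silane | CC(C)(C)[Si](C)(C)OC/C=C(/C)C=C | intermediate
11 | 9-[(3Z)-5-{[tert-butyl(dimethyl)silyl]oxy}-3-methylpent-3-en-1-yl]-9-borabicyclo[3.3.1]nonane | CC(C)(C)[Si](C)(C)OC/C=C(/C)CCB1C2CCCC1CCC2 | intermediate (not isolated)
12 | (2Z,6Z)-8-{[tert-butyl(dimethyl)silyl]oxy}-6-methyl-2-(4-methylpent-3-en-1-yl)octa-2,6-dien-1-ol | CC(C)(C)[Si](C)(C)OC/C=C(/C)CC/C=C(/CCC=C(C)C)CO | intermediate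
13 | (2Z,6Z)-8-{[tert-butyl(dimethyl)silyl]oxy}-6-methyl-2-(4-methylpent-3-en-1-yl)octa-2,6-dien-1-yl diethyl phosphate | CC(C)(C)[Si](C)(C)OC/C=C(/C)CC/C=C(/CCC=C(C)C)COP(=O)(OCC)OCC | intermediate
14 | 2,2'-methylenebis(4,4,5,5-tetramethyl-1,3,2-dioxaborolane) | CC1(C)OB(CB2OC(C)(C)C(C)(C)O2)OC1(C)C | starting material
15 | tert-butyl{[(2Z,6S)-3,11-dimethyl-7-methylidene-6-[(4,4,5,5-tetramethyl-1,3,2-dioxaborolan-2-yl)methyl]dodeca-2,10-dien-1-yl]oxy}dimethylsilane | C=C(CCC=C(C)C)[C@H](CC/C(C)=C\CO[Si](C)(C)C(C)(C)C)CB1OC(C)(C)C(C)(C)O1 | intermediate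
16 | (2Z,6S)-3,11-dimethyl-7-methylidene-6-[(4,4,5,5-tetramethyl-1,3,2-dioxaborolan-2-yl)methyl]dodeca-2,10-dien-1-ol | C=C(CCC=C(C)C)[C@H](CC/C(C)=C\CO)CB1OC(C)(C)C(C)(C)O1 | intermediate
17 | 2-[(2S,5Z)-7-chloro-5-methyl-2-(6-methylhepta-1,5-dien-2-yl)hept-5-en-1-yl]-4,4,5,5-tetramethyl-1,3,2-dioxaborolane | C=C(CCC=C(C)C)[C@H](CC/C(C)=C\CCl)CB1OC(C)(C)C(C)(C)O1 | intermediate
18 | 2-[(2S,5Z)-7-(benzenesulfonyl)-5-methyl-2-(6-methylhepta-1,5-dien-2-yl)hept-5-en-1-yl]-4,4,5,5-tetramethyl-1,3,2-dioxaborolane | C=C(CCC=C(C)C)[C@H](CC/C(C)=C\CS(=O)(=O)c1ccccc1)CB1OC(C)(C)C(C)(C)O1 | intermediate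
19 | (2E,6Z,9R,12Z)-14-(benzenesulfonyl)-6-{[tert-butyl(diphenyl)silyl]oxymethyl}-2,12-dimethyl-9-(6-methylhepta-1,5-dien-2-yl)tetradeca-2,6,12-trien-1-ol (same spatial arrangement at the stereocentre as in 18; the descriptor changes with the CIP priorities) | C=C(CCC=C(C)C)[C@H](CC/C(C)=C\CS(=O)(=O)c1ccccc1)C/C=C(/CC/C=C(\C)CO)CO[Si](c1ccccc1)(c1ccccc1)C(C)(C)C | intermediate
20 | tert-butyl{[(2Z,6E)-2-[(3R,6Z)-8-(benzenesulfonyl)-6-methyl-3-(6-methylhepta-1,5-dien-2-yl)oct-6-en-1-ylidene]-8-bromo-7-methyloct-6-en-1-yl]oxy}diphenylsilane (19 with CH2Br in place of CH2OH at C9) | C=C(CCC=C(C)C)[C@H](CC/C(C)=C\CS(=O)(=O)c1ccccc1)C/C=C(/CC/C=C(\C)CBr)CO[Si](c1ccccc1)(c1ccccc1)C(C)(C)C | intermediate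
21 | potassium salt of 20 deprotonated at the sulfone-bearing carbon C10 | C=C(CCC=C(C)C)[C@H](CC/C(C)=C\[CH-]S(=O)(=O)c1ccccc1)C/C=C(/CC/C=C(\C)CBr)CO[Si](c1ccccc1)(c1ccccc1)C(C)(C)C.[K+] | intermediate (not isolated)
22 | tert-butyl{[(1Z,4R,7Z,11E)-9-(benzenesulfonyl)-7,11-dimethyl-4-(6-methylhepta-1,5-dien-2-yl)cyclotetradeca-1,7,11-trien-1-yl]methoxy}diphenylsilane, both epimers at the sulfone carbon | C=C(CCC=C(C)C)[C@H]1C/C=C(\CO[Si](c2ccccc2)(c2ccccc2)C(C)(C)C)CC/C=C(\C)CC(S(=O)(=O)c2ccccc2)/C=C(/C)CC1 | intermediate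
23 | tert-butyl{[(1Z,4R,7Z,11E)-7,11-dimethyl-4-(6-methylhepta-1,5-dien-2-yl)cyclotetradeca-1,7,11-trien-1-yl]methoxy}diphenylsilane | C=C(CCC=C(C)C)[C@H]1C/C=C(\CO[Si](c2ccccc2)(c2ccccc2)C(C)(C)C)CC/C=C(\C)CC/C=C(/C)CC1 | intermediate
24 | [(1Z,4R,7Z,11E)-7,11-dimethyl-4-(6-methylhepta-1,5-dien-2-yl)cyclotetradeca-1,7,11-trien-1-yl]methanol | C=C(CCC=C(C)C)[C@H]1C/C=C(\CO)CC/C=C(\C)CC/C=C(/C)CC1 | target

**Totals and risk**

Total step count: 16. Longest linear sequence: 13 steps (8 to 24, steps 4–16).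

Steps most likely to fail:

Step 8 (the new step; the 2-alkyl substituent may slow the SN2' addition, erode the enantioselectivity or let SN2 product through). The fallback uses known chemistry, sets out from 12 and comes back at 15. Corey–Kim chlorination (NCS, Me2S, CH2Cl2) turns 12 into the allylic chloride tert-butyl{[(2Z,6Z)-7-(chloromethyl)-3,11-dimethyldodeca-2,6,10-trien-1-yl]oxy}dimethylsilane F1. The established copper/phosphoramidite-catalysed enantioselective SN2' alkylation of 2-substituted allylic chlorides with Grignard reagents, run with (isopropoxydimethylsilyl)methylmagnesium chloride (Cu(O2C-2-thienyl) 3 mol %, chiral phosphoramidite, CH2Cl2, −78 °C), gives tert-butyl{[(2Z,6S)-6-{[dimethyl(propan-2-yloxy)silyl]methyl}-3,11-dimethyl-7-methylidenedodeca-2,10-dien-1-yl]oxy}dimethylsilane F2. Tamao oxidation (H2O2, KF, KHCO3, THF/MeOH) gives (2S,5Z)-7-{[tert-butyl(dimethyl)silyl]oxy}-5-methyl-2-(6-methylhepta-1,5-dien-2-yl)hept-5-en-1-ol F3, and I2, PPh3, imidazole gives tert-butyl{[(2Z,6S)-6-(iodomethyl)-3,11-dimethyl-7-methylidenedodeca-2,10-dien-1-yl]oxy}dimethylsilane F4. Lithium–iodine exchange (t-BuLi, Et2O/pentane, −78 °C) and quenching with 2-isopropoxy-4,4,5,5-tetramethyl-1,3,2-dioxaborolane return 15.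

Step 12 (transmetalation of the β-branched primary alkyl pinacolboronate may be slow, leaving the allylic sulfone exposed to palladium). The fallback sets out from 18 and comes back at 19; it changes the metal that carries C2. NaBO3·4H2O (THF/H2O) oxidises 18 to (2S,5Z)-7-(benzenesulfonyl)-5-methyl-2-(6-methylhepta-1,5-dien-2-yl)hept-5-en-1-ol F5. I2, PPh3, imidazole gives {[(2Z,6S)-6-(iodomethyl)-3,11-dimethyl-7-methylidenedodeca-2,10-dien-1-yl]sulfonyl}benzene F6. Zinc insertion (Zn dust, LiCl, THF) gives iodo[(2S,5Z)-7-(benzenesulfonyl)-5-methyl-2-(6-methylhepta-1,5-dien-2-yl)hept-5-en-1-yl]zinc F7, which undergoes Negishi coupling with 7 at room temperature (Pd(OAc)2, SPhos, THF, slow addition so that the free hydroxyl of 7 is tolerated) to give 19.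

Step 14 (the 14-membered ring closure may give oligomers or stall). The fallback sets out from 7 and 18 and comes back at 22; it moves the ring-closing bond from C9–C10 to C2–C3. Appel bromination of 7 (CBr4, PPh3) gives {[(2Z,5E)-7-bromo-2-(iodomethylidene)-6-methylhept-5-en-1-yl]oxy}(tert-butyl)diphenylsilane F8. The potassium carbanion of 18 (KN(SiMe3)2, THF, −78 °C) is alkylated intermolecularly by F8 to give 2-[(2S,5Z,9E,13Z)-7-(benzenesulfonyl)-13-{[tert-butyl(diphenyl)silyl]oxymethyl}-14-iodo-5,9-dimethyl-2-(6-methylhepta-1,5-dien-2-yl)tetradeca-5,9,13-trien-1-yl]-4,4,5,5-tetramethyl-1,3,2-dioxaborolane F9, which holds both the boronate and the iodoalkene. Intramolecular B-alkyl Suzuki–Miyaura coupling under high dilution (Pd(OAc)2, RuPhos, KOH, THF/H2O, 0.002 M, 45 °C) closes the ring to 22.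

**Further compounds**

F1 | step 8 | tert-butyl{[(2Z,6Z)-7-(chloromethyl)-3,11-dimethyldodeca-2,6,10-trien-1-yl]oxy}dimethylsilane | CC(C)(C)[Si](C)(C)OC/C=C(/C)CC/C=C(/CCC=C(C)C)CCl
F2 | step 8 | tert-butyl{[(2Z,6S)-6-{[dimethyl(propan-2-yloxy)silyl]methyl}-3,11-dimethyl-7-methylidenedodeca-2,10-dien-1-yl]oxy}dimethylsilane | C=C(CCC=C(C)C)[C@H](CC/C(C)=C\CO[Si](C)(C)C(C)(C)C)C[Si](C)(C)OC(C)C
F3 | step 8 | (2S,5Z)-7-{[tert-butyl(dimethyl)silyl]oxy}-5-methyl-2-(6-methylhepta-1,5-dien-2-yl)hept-5-en-1-ol | C=C(CCC=C(C)C)[C@H](CC/C(C)=C\CO[Si](C)(C)C(C)(C)C)CO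
F4 | step 8 | tert-butyl{[(2Z,6S)-6-(iodomethyl)-3,11-dimethyl-7-methylidenedodeca-2,10-dien-1-yl]oxy}dimethylsilane | C=C(CCC=C(C)C)[C@H](CC/C(C)=C\CO[Si](C)(C)C(C)(C)C)CI
F5 | step 12 | (2S,5Z)-7-(benzenesulfonyl)-5-methyl-2-(6-methylhepta-1,5-dien-2-yl)hept-5-en-1-ol | C=C(CCC=C(C)C)[C@H](CC/C(C)=C\CS(=O)(=O)c1ccccc1)CO
F6 | step 12 | {[(2Z,6S)-6-(iodomethyl)-3,11-dimethyl-7-methylidenedodeca-2,10-dien-1-yl]sulfonyl}benzene | C=C(CCC=C(C)C)[C@H](CC/C(C)=C\CS(=O)(=O)c1ccccc1)CI
F7 | step 12 | iodo[(2S,5Z)-7-(benzenesulfonyl)-5-methyl-2-(6-methylhepta-1,5-dien-2-yl)hept-5-en-1-yl]zinc | C=C(CCC=C(C)C)[C@H](CC/C(C)=C\CS(=O)(=O)c1ccccc1)C[Zn]I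
F8 | step 14 | {[(2Z,5E)-7-bromo-2-(iodomethylidene)-6-methylhept-5-en-1-yl]oxy}(tert-butyl)diphenylsilane | I/C=C(/CC/C=C(\C)CBr)CO[Si](c1ccccc1)(c1ccccc1)C(C)(C)C
F9 | step 14 | 2-[(2S,5Z,9E,13Z)-7-(benzenesulfonyl)-13-{[tert-butyl(diphenyl)silyl]oxymethyl}-14-iodo-5,9-dimethyl-2-(6-methylhepta-1,5-dien-2-yl)tetradeca-5,9,13-trien-1-yl]-4,4,5,5-tetramethyl-1,3,2-dioxaborolane, both epimers at the sulfone carbon | C=C(CCC=C(C)C)[C@H](CC/C(C)=C\C(C/C(C)=C/CC/C(CO[Si](c1ccccc1)(c1ccccc1)C(C)(C)C)=C/I)S(=O)(=O)c1ccccc1)CB1OC(C)(C)C(C)(C)O1
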